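**Strategy.** The route rests on disconnecting the C8–C12 bond (prostanoid numbering) of the 4-oxygenated cyclopent-2-enone ring. A tertiary carbinol (C12) next to the ketone α-carbon (C8) is the retron of a Piancatelli rearrangement. A cheap 2,5-disubstituted furan, {5-[(Z)-oct-2-enyl]furan-2-yl}methanol, already holds C9–C12. A chiral Brønsted acid and water dearomatize it, and 4π-conrotatory closure of the resulting hydroxypentadienyl cation builds the carbocycle, the C9 ketone, the C10=C11 enone and the C12 stereocentre in one operation. Chlorination at C10, a (Z)-enol triflate at C7 and a Suzuki coupling then add the remaining atoms.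

Key step: step 3

Remark: atoms are numbered as in prostanoids (C1 ester carbon, C8–C12 ring, C13–C20 octenyl chain), the target being the (5E,7Z,12R,14Z) isomer; the (R)-configured acid in step 3 is assumed to induce the (S)-carbinol, and its antipode is used if the sense of induction proves opposite.

Step 1
Reactants: 1 (2Z)-oct-2-en-1-ol
Product: 2 (2Z)-1-bromooct-2-ene
Conditions: CBr4, PPh3, CH2Cl2, 0 °C
Reagents that add atoms: carbon tetrabromide, BrC(Br)(Br)Br
Why: Appel bromination of a primary allylic alcohol proceeds by SN2 displacement of the alkoxyphosphonium ion under neutral conditions and should keep the Z-alkene in place.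

Step 2
Reactants: 3 furan-2-ylmethanol; 2 (2Z)-1-bromooct-2-ene
Product: 5 {5-[(2Z)-oct-2-en-1-yl]furan-2-yl}methanol, via dilithiated furfuryl alcohol 4 (not isolated)
Conditions: n-BuLi (2.2 equiv), TMEDA, THF, −78 to 0 °C; then 2, −78 °C to rt; H2O
Reagents that add atoms: none
Why: Double deprotonation (O–H, then the most acidic ring C–H at the free α-position) gives a dianion whose furyllithium carbon should be alkylated by SN2 displacement on the primary allylic bromide, as in classical 2-furyllithium allylations, while the lithium alkoxide stays inert.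

Step 3
Reactants: 5 {5-[(2Z)-oct-2-en-1-yl]furan-2-yl}methanol
Product: 8 (4S)-4-hydroxy-4-[(2Z)-oct-2-en-1-yl]cyclopent-2-en-1-one, via dihydrofuranol hemiketal 6 (not isolated), via hydroxypentadienyl cation 7 (not isolated)
Conditions: (R)-3,3'-bis(2,4,6-triisopropylphenyl)-1,1'-binaphthyl-2,2'-diyl N-triflylphosphoramide (10 mol%), H2O (5 equiv), toluene, 40 °C
Reagents that add atoms: water, O
Why: Proposed new method: the acid ionises the furfuryl alcohol to a 2-methylidenefuranium ion, water adds at the octenyl-bearing ring carbon, hemiketal 6 opens to the Z-configured 1,4-dihydroxypentadienyl cation 7, and thermal 4π-conrotatory electrocyclization joins its two termini (C8 and C12) before proton loss gives the enone. The closest known reactions are the racemic Piancatelli rearrangement of 5-alkylated 2-furylcarbinols (hot water or ZnCl2), the chiral-phosphoric-acid-catalysed aza-Piancatelli rearrangement and chiral-Brønsted-acid-catalysed Nazarov cyclizations; enantiocontrol of the water-terminated variant with a primary carbinol is the untested part. The cyclopentenone ring closes by 4π-conrotatory electrocyclic ring closure (formally 5-endo-trig), and the former furan oxygen ends as the C9 carbonyl oxygen. The only new stereocenter, C12, is set by torquoselectivity: the chiral phosphoramide anion is hydrogen-bonded to both O–H groups of cation 7 and should allow only one sense of conrotation, so that the hydroxyl-bearing terminus offers a single enantiotopic face to the CH2 terminus. The step needs water capture at the ring carbon, which the cation secures because attack at the exocyclic CH2 only returns 5, and an untouched Z-alkene, which is insulated by a CH2 group and is not protonated under these mild conditions. The catalyst antipode is chosen to deliver the (S)-alcohol.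

Step 4
Reactants: 8 (4S)-4-hydroxy-4-[(2Z)-oct-2-en-1-yl]cyclopent-2-en-1-one
Product: 9 (4S)-4-hydroxy-4-[(2Z)-oct-2-en-1-yl]-6-oxabicyclo[3.1.0]hexan-2-one (both epoxide diastereomers)
Conditions: 30% aq. H2O2, NaOH (0.1 equiv), MeOH, 0 °C
Reagents that add atoms: hydrogen peroxide, OO
Why: Weitz–Scheffer nucleophilic epoxidation should touch only the electron-poor enone (the isolated Z-alkene is inert to HOO−), and since H2O2 is far more acidic than the tertiary alcohol no alkoxide capable of retro-aldol opening is formed; the two new epoxide stereocenters are erased in step 5.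

Step 5
Reactants: 9 (4S)-4-hydroxy-4-[(2Z)-oct-2-en-1-yl]-6-oxabicyclo[3.1.0]hexan-2-one
Product: 11 (4S)-2-chloro-4-hydroxy-4-[(2Z)-oct-2-en-1-yl]cyclopent-2-en-1-one, via chlorohydrin 10 (not isolated)
Conditions: conc. aq. HCl, THF, 0 °C to rt
Reagents that add atoms: hydrogen chloride, Cl
Why: Acid-mediated opening of the epoxy ketone by chloride at the α-carbon (SN2 at C10, away from the neopentyl C11) followed by acid-catalysed β-elimination of water should give the α-chloroenone, while ionisation of the tertiary carbinol is disfavoured because the cation would sit at the γ-position of the enone.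

Step 6
Reactants: 11 (4S)-2-chloro-4-hydroxy-4-[(2Z)-oct-2-en-1-yl]cyclopent-2-en-1-one
Product: 12 (4S)-2-chloro-4-[(2Z)-oct-2-en-1-yl]-4-(triethylsilyloxy)cyclopent-2-en-1-one
Conditions: Et3SiOTf, 2,6-lutidine, CH2Cl2, −78 to 0 °C
Reagents that add atoms: triethylsilyl trifluoromethanesulfonate, CC[Si](CC)(CC)OS(=O)(=O)C(F)(F)F
Why: Silylation of the hindered tertiary alcohol with a silyl triflate and a non-nucleophilic base masks the hydroxyl so that the enolate of step 7 can neither be quenched nor open by retro-aldol cleavage.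

Step 7
Reactants: 12 (4S)-2-chloro-4-[(2Z)-oct-2-en-1-yl]-4-(triethylsilyloxy)cyclopent-2-en-1-one
Product: 14 {(Z)-[(5R)-3-chloro-5-[(2Z)-oct-2-en-1-yl]-2-oxo-5-(triethylsilyloxy)cyclopent-3-en-1-ylidene]methyl} trifluoromethanesulfonate, via lithium enolate 13 (not isolated)
Conditions: LiN(SiMe3)2 (1.1 equiv), THF, −78 °C; CF3CH2OCHO; then N-(5-chloropyridin-2-yl)triflimide, −78 to 0 °C
Reagents that add atoms: 2,2,2-trifluoroethyl formate, O=COCC(F)(F)F; N-(5-chloropyridin-2-yl)-1,1,1-trifluoro-N-(trifluoromethylsulfonyl)methanesulfonamide, FC(F)(F)S(=O)(=O)N(c1ccc(Cl)cn1)S(=O)(=O)C(F)(F)F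
Why: Kinetic enolisation at C8 (the only enolisable position), Claisen-type C-formylation and O-sulfonylation of the lithium-chelated β-ketoaldehyde enolate at the aldehyde-derived oxygen should give the enol triflate with O–Tf cis to the ring carbonyl, because both the lithium chelate and allylic strain against the quaternary C12 hold that oxygen on the carbonyl side.

Step 8
Reactants: 15 methyl hex-5-ynoate
Product: 16 methyl (5E)-6-(4,4,5,5-tetramethyl-1,3,2-dioxaborolan-2-yl)hex-5-enoate
Conditions: pinacolborane, Cp2Zr(H)Cl (5 mol%), Et3N (10 mol%), neat, 60 °C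
Reagents that add atoms: pinacolborane, CC1(C)OBOC1(C)C
Why: Zirconium-catalysed hydroboration of the terminal alkyne is a syn, anti-Markovnikov addition that should give the (E)-alkenylboronate and tolerate the ester.

Step 9
Reactants: 14 {(Z)-[(5R)-3-chloro-5-[(2Z)-oct-2-en-1-yl]-2-oxo-5-(triethylsilyloxy)cyclopent-3-en-1-ylidene]methyl} trifluoromethanesulfonate; 16 methyl (5E)-6-(4,4,5,5-tetramethyl-1,3,2-dioxaborolan-2-yl)hex-5-enoate
Product: 17 methyl (5E,7Z,12R,14Z)-10-chloro-9-oxo-12-(triethylsilyloxy)prosta-5,7,10,14-tetraen-1-oate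
Conditions: PdCl2(dppf) (5 mol%), K3PO4, THF/H2O, 25 °C, dark
Reagents that add atoms: none
Why: Suzuki–Miyaura coupling proceeds with retention at both sp2 partners, so the (Z)-enol triflate and the (E)-boronate should give the 7Z,5E-dienone; the vinylogous acyl triflate adds to palladium far faster than the C10–Cl bond, and the chelating dppf leaves no free phosphine to isomerise the product.

Step 10
Reactants: 17 methyl (5E,7Z,12R,14Z)-10-chloro-9-oxo-12-(triethylsilyloxy)prosta-5,7,10,14-tetraen-1-oate
Product: 18 methyl (5E,7Z,12R,14Z)-10-chloro-12-hydroxy-9-oxoprosta-5,7,10,14-tetraen-1-oate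
Conditions: 48% aq. HF, MeCN, 0 °C, dark
Reagents that add atoms: none
Why: Fluoride-assisted acidic desilylation cleaves only the Si–O bond and should leave the ester, the chlorodienone and all alkene geometries untouched.

Step 11
Reactants: 18 methyl (5E,7Z,12R,14Z)-10-chloro-12-hydroxy-9-oxoprosta-5,7,10,14-tetraen-1-oate
Product: 19 methyl (5E,7Z,12R,14Z)-12-acetoxy-10-chloro-9-oxoprosta-5,7,10,14-tetraen-1-oate
Conditions: Ac2O, Sc(OTf)3 (2 mol%), MeCN, −20 °C, dark
Reagents that add atoms: acetic anhydride, CC(=O)OC(C)=O
Why: Lewis-acid-catalysed acylation of the tertiary alcohol avoids nucleophilic amines that could add reversibly to the cross-conjugated dienone and erode the 7Z geometry, and since the C12–O bond is not broken the configuration is retained.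

**Compound list**

1 | (2Z)-oct-2-en-1-ol | CCCCC/C=C\CO | starting material
2 | (2Z)-1-bromooct-2-ene | CCCCC/C=C\CBr | intermediate
3 | furan-2-ylmethanol | OCc1ccco1 | starting material
4 | lithium (5-lithiofuran-2-yl)methanolate (not isolated) | [Li]OCc1ccc([Li])o1 | intermediate
5 | {5-[(2Z)-oct-2-en-1-yl]furan-2-yl}methanol | CCCCC/C=C\Cc1ccc(CO)o1 | intermediate
6 | 2-methylidene-5-[(2Z)-oct-2-en-1-yl]-2,5-dihydrofuran-5-ol (not isolated) | CCCCC/C=C\CC1(O)C=CC(=C)O1 | intermediate
7 | ring-opened (Z)-1,4-dihydroxypentadienyl cation, paired with the chiral phosphoramide anion (not isolated) | CCCCC/C=C\CC(=[OH+])/C=C\C(O)=C | intermediate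
8 | (4S)-4-hydroxy-4-[(2Z)-oct-2-en-1-yl]cyclopent-2-en-1-one | CCCCC/C=C\C[C@@]1(O)C=CC(=O)C1 | intermediate
9 | (4S)-4-hydroxy-4-[(2Z)-oct-2-en-1-yl]-6-oxabicyclo[3.1.0]hexan-2-one, both epoxide diastereomers | CCCCC/C=C\C[C@@]1(O)C2OC2C(=O)C1 | intermediate
10 | 2-chloro-3,4-dihydroxy-4-[(2Z)-oct-2-en-1-yl]cyclopentan-1-one, carbinol carbon as in 8 (not isolated) | CCCCC/C=C\C[C@@]1(O)C(O)C(Cl)C(=O)C1 | intermediate
11 | (4S)-2-chloro-4-hydroxy-4-[(2Z)-oct-2-en-1-yl]cyclopent-2-en-1-one | CCCCC/C=C\C[C@@]1(O)C=C(Cl)C(=O)C1 | intermediate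
12 | (4S)-2-chloro-4-[(2Z)-oct-2-en-1-yl]-4-(triethylsilyloxy)cyclopent-2-en-1-one | CCCCC/C=C\C[C@@]1(O[Si](CC)(CC)CC)C=C(Cl)C(=O)C1 | intermediate
13 | lithium (Z)-enolate of the 5-formyl ketone, chelated (not isolated) | CCCCC/C=C\C[C@@]1(O[Si](CC)(CC)CC)C=C(Cl)C(=O)/C1=C\O[Li] | intermediate
14 | {(Z)-[(5R)-3-chloro-5-[(2Z)-oct-2-en-1-yl]-2-oxo-5-(triethylsilyloxy)cyclopent-3-en-1-ylidene]methyl} trifluoromethanesulfonate | CCCCC/C=C\C[C@@]1(O[Si](CC)(CC)CC)C=C(Cl)C(=O)/C1=C\OS(=O)(=O)C(F)(F)F | intermediate
15 | methyl hex-5-ynoate | C#CCCCC(=O)OC | starting material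
16 | methyl (5E)-6-(4,4,5,5-tetramethyl-1,3,2-dioxaborolan-2-yl)hex-5-enoate | COC(=O)CCC/C=C/B1OC(C)(C)C(C)(C)O1 | intermediate
17 | methyl (5E,7Z,12R,14Z)-10-chloro-9-oxo-12-(triethylsilyloxy)prosta-5,7,10,14-tetraen-1-oate | CCCCC/C=C\C[C@@]1(O[Si](CC)(CC)CC)C=C(Cl)C(=O)/C1=C\C=C\CCCC(=O)OC | intermediate
18 | methyl (5E,7Z,12R,14Z)-10-chloro-12-hydroxy-9-oxoprosta-5,7,10,14-tetraen-1-oate | CCCCC/C=C\C[C@@]1(O)C=C(Cl)C(=O)/C1=C\C=C\CCCC(=O)OC | intermediate
19 | methyl (5E,7Z,12R,14Z)-12-acetoxy-10-chloro-9-oxoprosta-5,7,10,14-tetraen-1-oate | CCCCC/C=C\C[C@@]1(OC(C)=O)C=C(Cl)C(=O)/C1=C\C=C\CCCC(=O)OC | target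

**Step count.** Total: 11 steps. Longest linear sequence: 10 steps (steps 1–7 and 9–11); step 8 is a one-step side branch.

**Steps most likely to fail**

1. Step 3 (key step). The primary furfuryl alcohol may ionise too slowly under an acid mild enough to keep a tight chiral ion pair, so that furan oligomerisation or weak torquoselectivity (low enantiomeric purity) results. The fallback uses known chemistry, sets out from 5 and returns at 8. Compound 5 is rearranged under established racemic Piancatelli conditions for 5-alkylated furylcarbinols (ZnCl2, acetone–H2O, reflux, or hot water in a sealed vessel) to racemic 4-hydroxy-4-[(2Z)-oct-2-en-1-yl]cyclopent-2-en-1-one F1. Its enantiomers are separated by preparative chromatography on a chiral stationary phase; the (S)-enantiomer is 8 and (4R)-4-hydroxy-4-[(2Z)-oct-2-en-1-yl]cyclopent-2-en-1-one F2 is set aside.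

2. Step 7. Sulfonylation may proceed through a non-chelated enolate (loss of geometric control), the vinylogous acyl triflate may hydrolyse on work-up, or the enolate may expel silanolate. The fallback sets out from 12 and returns at 17, so steps 8 and 9 are then not needed. Compound 12 is deprotonated with LiN(i-Pr)2 at −78 °C and the enolate is transmetalated with Cp2ZrCl2, since zirconium enolates of cyclic ketones favour erythro aldols. Addition to methyl (5E)-7-oxohept-5-enoate F3 (one Wittig step from commercial methyl 5-oxopentanoate and Ph3P=CHCHO) should give the erythro aldol methyl (5E)-7-hydroxy-7-[3-chloro-5-[(2Z)-oct-2-en-1-yl]-2-oxo-5-(triethylsilyloxy)cyclopent-3-en-1-yl]hept-5-enoate F4. Stereospecific syn-dehydration of F4 with DCC and CuCl then leads to 17, because syn-elimination from the erythro aldol places C6 cis to C9.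

3. Step 9. Aqueous base may hydrolyse the vinylogous triflate faster than transmetalation occurs, or base and palladium may isomerise the 7Z-dienone to the 7E isomer. The fallback sets out from 14 and returns at 17. It is a base-free Stille coupling (Pd2(dba)3, AsPh3, NMP, 25 °C, dark) of 14 with methyl (5E)-6-(tributylstannyl)hex-5-enoate F5, which is made from 15 by palladium-catalysed hydrostannation (Bu3SnH, PdCl2(PPh3)2).

**Further compounds**

F1 | step 3 | racemic 4-hydroxy-4-[(2Z)-oct-2-en-1-yl]cyclopent-2-en-1-one | CCCCC/C=C\CC1(O)C=CC(=O)C1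
F2 | step 3 | (4R)-4-hydroxy-4-[(2Z)-oct-2-en-1-yl]cyclopent-2-en-1-one | CCCCC/C=C\C[C@]1(O)C=CC(=O)C1
F3 | step 7 | methyl (5E)-7-oxohept-5-enoate | COC(=O)CCC/C=C/C=O
F4 | step 7 | methyl (5E)-7-hydroxy-7-[3-chloro-5-[(2Z)-oct-2-en-1-yl]-2-oxo-5-(triethylsilyloxy)cyclopent-3-en-1-yl]hept-5-enoate, erythro at C7/C8, carbinol carbon C12 as in 12 | CCCCC/C=C\C[C@@]1(O[Si](CC)(CC)CC)C=C(Cl)C(=O)C1C(O)/C=C/CCCC(=O)OC
F5 | step 9 | methyl (5E)-6-(tributylstannyl)hex-5-enoate | COC(=O)CCC/C=C/[Sn](CCCC)(CCCC)CCCC
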